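**Retrosynthetic overview**

1. The O6 ester, the 6α-hydroxyl (enolate hydroxylation beside the C7 ketone), the 5α-hydrogen (hydroxyl-directed hydrogenation), the 8α,9α-diol (dihydroxylation of a C8=C9 enone), the C8 methyl (enolate methylation) and the C7 ketone (allylic oxidation) all trace back to one handle, the C5=C6 alkene of a bicyclo[5.3.0]dec-5-ene.
2. Feature: the quaternary methyl-bearing ring-fusion carbon C1 is bonded to C2 and C5 inside the five-membered ring C1–C2–C3–C4–C5. Breaking C1–C2 and joining C2 to C5 gives a cyclobutane (C2–C3–C4–C5) spiro-fused at C5 to a cycloheptene with a C1=C10 alkene; the forward step is the cationic 1,2-shift with ring enlargement.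
3. The spiro acetate comes from (S)-5-methylspiro[3.6]dec-5-en-1-one by isopropyl addition and acetylation. The spiroketone comes from a 1-cycloheptenylcyclopropanol allylic carbonate by palladium-catalysed ring expansion, with the spiro configuration relayed from a carbinol centre set by oxazaborolidine reduction.
4. The cyclopropanol comes from a Kulinkovich reaction on an enoate made from cycloheptane-1,3-dione by C-methylation, enol triflate formation and methoxycarbonylation.
5. Ring order: seven-membered ring (bought), then cyclopropane, then cyclobutanone, then five-membered ring (key step).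

Key step: step 10

Remark 1: bicyclic compounds carry daucane numbering (C1 ring-fusion CMe, C4 isopropyl carbinol, C5 ring-fusion CH, C6 to C10 round the seven-membered ring, C14 the methyl on C8); β is the face of the C1 methyl.
Remark 2: the sense of the oxazaborolidine reduction in step 4 is assigned by the usual model with the fully substituted alkene carbon as the large group.
Remark 3: the target is taken as the open 4-hydroxy-7-ketone of the given SMILES, not as a C4–O–C7 hemiketal.

**Route**

Step 1
Reactants: 1 cycloheptane-1,3-dione; 2 iodomethane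
Product: 3 2-methylcycloheptane-1,3-dione
Conditions: MeI, K2CO3, acetone, 55 °C
Reagents that add atoms: iodomethane, CI
Why: Enolate alkylation of the 1,3-dione at the doubly activated C2 installs the carbon that becomes the C1 methyl.

Step 2
Reactants: 3 2-methylcycloheptane-1,3-dione
Product: 4 2-methyl-3-oxocyclohept-1-en-1-yl trifluoromethanesulfonate
Conditions: Tf2O, Et3N, CH2Cl2, −78 → 0 °C
Reagents that add atoms: trifluoromethanesulfonic anhydride, O=S(=O)(OS(=O)(=O)C(F)(F)F)C(F)(F)F
Why: Enol triflate formation by O-sulfonylation of the dione enolate can give only one product because the dione is symmetric.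

Step 3
Reactants: 4 2-methyl-3-oxocyclohept-1-en-1-yl trifluoromethanesulfonate
Product: 5 methyl 2-methyl-3-oxocyclohept-1-ene-1-carboxylate
Conditions: Pd(OAc)2 (5 mol%), PPh3, CO (1 atm), MeOH, Et3N, DMF, 60 °C
Reagents that add atoms: carbon monoxide, [C-]#[O+]; methanol, CO
Why: Palladium-catalysed alkoxycarbonylation (oxidative addition of the vinyl triflate to zerovalent palladium, CO insertion, methanolysis) gives the enoate without touching the ketone.

Step 4
Reactants: 5 methyl 2-methyl-3-oxocyclohept-1-ene-1-carboxylate
Product: 6 methyl (3R)-3-hydroxy-2-methylcyclohept-1-ene-1-carboxylate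
Conditions: (S)-2-methyl-CBS-oxazaborolidine (20 mol%), catecholborane, toluene, −78 °C
Reagents that add atoms: none
Why: Corey–Bakshi–Shibata reduction, in which the bound ketone presents the fully substituted alkene carbon as the large group, should give the (R)-carbinol that is later relayed to the spiro carbon, and the conjugated ester is left alone.

Step 5
Reactants: 6 methyl (3R)-3-hydroxy-2-methylcyclohept-1-ene-1-carboxylate; 7 ethylmagnesium bromide
Product: 8 (1R)-3-(1-hydroxycyclopropyl)-2-methylcyclohept-2-en-1-ol
Conditions: EtMgBr (4.5 equiv), Ti(OiPr)4 (1 equiv), THF, 0 °C → rt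
Reagents that add atoms: ethylmagnesium bromide, CC[Mg]Br
Why: Kulinkovich cyclopropanation, in which the titanacyclopropane from EtMgBr and Ti(OiPr)4 adds twice to the ester carbonyl, gives the 1-alkenylcyclopropanol while the free hydroxyl is carried as its magnesium alkoxide and the carbinol centre is untouched.

Step 6
Reactants: 8 (1R)-3-(1-hydroxycyclopropyl)-2-methylcyclohept-2-en-1-ol
Product: 9 (1R)-3-(1-hydroxycyclopropyl)-2-methylcyclohept-2-en-1-yl methyl carbonate
Conditions: ClCO2Me (1.1 equiv), pyridine, CH2Cl2, −20 °C
Reagents that add atoms: methyl chloroformate, COC(=O)Cl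
Why: Carbonate formation with the chloroformate should occur at the secondary allylic hydroxyl, since the tertiary cyclopropanol acylates much more slowly at low temperature with one equivalent of reagent.

Step 7
Reactants: 9 (1R)-3-(1-hydroxycyclopropyl)-2-methylcyclohept-2-en-1-yl methyl carbonate
Product: 10 (4S)-5-methylspiro[3.6]dec-5-en-1-one
Conditions: Pd2(dba)3·CHCl3 (2.5 mol%), dppe (6 mol%), THF, 50 °C
Reagents that add atoms: none
Why: In this palladium-catalysed Wagner–Meerwein-type ring expansion of a 1-alkenylcyclopropanol, zerovalent palladium ionises the carbonate with inversion and the alkoxide-driven 1,2-shift of a cyclopropane carbon attacks the carbinol-bearing allyl terminus anti to palladium, so that the carbonate stereocentre is relayed to the (S)-spiro quaternary centre, a relay that is needed because a cyclic π-allyl complex with unlike termini cannot exchange faces.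

Step 8
Reactants: 10 (4S)-5-methylspiro[3.6]dec-5-en-1-one; 11 isopropylmagnesium chloride
Product: 12 (1R,4S)-1-isopropyl-5-methylspiro[3.6]dec-5-en-1-ol
Conditions: iPrMgCl, CeCl3 (anhydrous), THF, −78 °C
Reagents that add atoms: isopropylmagnesium chloride, CC(C)[Mg]Cl
Why: 1,2-Addition of the organocerium reagent (CeCl3 suppresses enolisation and β-hydride reduction) should occur on the cyclobutanone face anti to the methyl-bearing alkene carbon on the spiro centre (Felkin–Anh, anti to the alkenyl branch), which places the hydroxyl cis to that carbon and sets the (1R)-carbinol, the future C4.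

Step 9
Reactants: 12 (1R,4S)-1-isopropyl-5-methylspiro[3.6]dec-5-en-1-ol
Product: 13 (1R,4S)-1-isopropyl-5-methylspiro[3.6]dec-5-en-1-yl acetate
Conditions: Ac2O, Et3N, DMAP, CH2Cl2, rt → 40 °C
Reagents that add atoms: acetic anhydride, CC(=O)OC(C)=O
Why: DMAP-catalysed acylation of the tertiary cyclobutanol gives the acetate that tempers the oxygen lone pair in the cationic step, and no stereocentre is affected.

Step 10
Reactants: 13 (1R,4S)-1-isopropyl-5-methylspiro[3.6]dec-5-en-1-yl acetate
Product: 14 14-nordauc-5-en-4β-yl acetate (4β-acetoxy-4α-isopropyl-1β-methylbicyclo[5.3.0]dec-5-ene)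
Conditions: Tf2NH (20 mol%), CH2Cl2, −78 → −20 °C; then Et3N
Reagents that add atoms: none
Why: Markovnikov protonation of the C1=C10 alkene at C10 gives the tertiary C1 cation beside the strained spiro carbon C5, the cyclobutane bond C5–C2 shifts to C1 with release of four-ring strain, and the tertiary C5 cation loses a proton from C6, its only hydrogen-bearing neighbour, to give the C5=C6 alkene and return the proton. The closest known reaction type is the acid-promoted ring expansion of alkenyl- and alkylidene-cyclobutanes through cyclobutylcarbinyl cations to fused cyclopentanes. The five-membered ring C1–C2–C3–C4–C5 is closed by enlargement of the four-membered ring (a 1,2-carbon shift, not an end-to-end cyclisation), and the same event makes the C1–C5 bond shared by both rings. The new quaternary stereocentre C1 is controlled by the spiro configuration at C5, because C2 lies on the α face of the seven-membered ring and can only migrate suprafacially to the α lobe of the C1 cation, leaving the methyl β and cis to the C4 acetoxy group. The step needs migration of C2 and not C4, and proton loss instead of fragmentation or capture; the acetoxy group makes C4 a poor migrating carbon and weakens the oxygen push that would drive Grob-type opening or a semipinacol shift. A catalytic acid with the non-nucleophilic triflimide counter-ion at low temperature leaves proton loss from C6 as the only productive exit, and any acetoxonium ion formed from the neighbouring acetate can reopen.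

Step 11
Reactants: 14 14-nordauc-5-en-4β-yl acetate
Product: 15 4β-acetoxy-14-nordauc-5-en-7-one
Conditions: Rh2(cap)4 (dirhodium tetracaprolactamate, 1 mol%), tBuOOH (70% aq.), ClCH2CH2Cl, 40 °C
Reagents that add atoms: tert-butyl hydroperoxide, CC(C)(C)OO
Why: Radical allylic oxidation by tert-butylperoxy radicals attacks the only allylic C–H bonds of the C5=C6 alkene, those at C7 (C1 and C4 are quaternary), and gives the enone.

Step 12
Reactants: 15 4β-acetoxy-14-nordauc-5-en-7-one; 2 iodomethane
Product: 16 4β-acetoxydauc-5-en-7-one (C8 epimers)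
Conditions: LiN(SiMe3)2, THF, −78 °C; MeI, −78 → −20 °C
Reagents that add atoms: iodomethane, CI
Why: Enolate alkylation is regiospecific because C8 is the only enolisable position of the enone (both γ carbons are quaternary), and the C8 configuration is irrelevant since C8 becomes sp2 in the next step.

Step 13
Reactants: 16 4β-acetoxydauc-5-en-7-one
Product: 18 4β-acetoxydauca-5,8-dien-7-one, via trimethylsilyl dienol ether 17 (not isolated)
Conditions: Me3SiOTf, Et3N, CH2Cl2, 0 °C; then Pd(OAc)2 (1.1 equiv), MeCN, rt
Reagents that add atoms: none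
Why: Saegusa–Ito oxidation, in which enol silylation toward C8 (again the only direction) is followed by syn β-hydride loss of a ring hydrogen at C9 from the divalent palladium enolate, should give the endocyclic cross-conjugated dienone.

Step 14
Reactants: 18 4β-acetoxydauca-5,8-dien-7-one
Product: 19 4β-acetoxy-8α,9α-dihydroxydauc-5-en-7-one
Conditions: OsO4 (5 mol%), NMO, acetone/H2O, rt
Reagents that add atoms: osmium tetroxide, O=[Os](=O)(=O)=O; N-methylmorpholine N-oxide, C[N+]1([O-])CCOCC1; water, O
Why: Upjohn syn-dihydroxylation selects C8=C9 because C5=C6 is shielded by the quaternary carbons C1 and C4, and the reagent should approach anti to the pseudo-axial β-methyl on C1, setting 8α-OH and 9α-OH together.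

Step 15
Reactants: 19 4β-acetoxy-8α,9α-dihydroxydauc-5-en-7-one
Product: 20 4β-acetoxy-8α,9α-dihydroxy-5α-daucan-7-one
Conditions: H2 (1 atm), [Ir(cod)(PCy3)(py)]PF6 (10 mol%), CH2Cl2, rt
Reagents that add atoms: none
Why: Hydroxyl-directed hydrogenation with the cationic iridium catalyst should deliver both hydrogens to the α face, because the 8α-hydroxyl (homoallylic to C5=C6 through C7) binds the metal, and this sets the 5α-hydrogen of the trans ring fusion on an alkene that this catalyst class can still reduce.

Step 16
Reactants: 20 4β-acetoxy-8α,9α-dihydroxy-5α-daucan-7-one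
Product: 21 4β-acetoxy-8α,9α-(isopropylidenedioxy)-5α-daucan-7-one
Conditions: Me2C(OMe)2, PPTS, CH2Cl2, rt
Reagents that add atoms: 2,2-dimethoxypropane, COC(C)(C)OC
Why: Acid-catalysed transketalisation of the cis-diol gives the acetonide, which masks the β-hydroxy ketone against retro-aldol cleavage in the basic steps that follow.

Step 17
Reactants: 21 4β-acetoxy-8α,9α-(isopropylidenedioxy)-5α-daucan-7-one
Product: 22 4β-hydroxy-8α,9α-(isopropylidenedioxy)-5α-daucan-7-one
Conditions: NaOMe (cat.), MeOH, 50 °C
Reagents that add atoms: none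
Why: Zemplén-type transesterification removes the tertiary acetate before the aryl ester is introduced, and no stereocentre is at risk because the C6 methylene is the only acidic position of the ketone.

Step 18
Reactants: 22 4β-hydroxy-8α,9α-(isopropylidenedioxy)-5α-daucan-7-one
Product: 23 4β,6α-dihydroxy-8α,9α-(isopropylidenedioxy)-5α-daucan-7-one
Conditions: KN(SiMe3)2 (2.3 equiv), THF, −78 °C; 2-(phenylsulfonyl)-3-phenyloxaziridine, −78 °C; AcOH
Reagents that add atoms: 2-(phenylsulfonyl)-3-phenyloxaziridine, O=S(=O)(c1ccccc1)N1OC1c1ccccc1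
Why: Enolate hydroxylation with the N-sulfonyloxaziridine (Davis-type) occurs at C6, the only enolisable position, and oxygen should enter from the α face, anti to the β-methyl groups on C1 and C8 and the β-alkoxide on C4, to set the equatorial 6α-hydroxyl.

Step 19
Reactants: 24 4-hydroxybenzoic acid
Product: 26 4-(methoxymethoxy)benzoic acid, via methoxymethyl 4-(methoxymethoxy)benzoate 25 (not isolated)
Conditions: MOMCl (2.5 equiv), iPr2NEt, CH2Cl2, 0 °C → rt; then NaOH, MeOH/H2O; HCl to pH 4
Reagents that add atoms: chloromethyl methyl ether, COCCl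
Why: Exhaustive methoxymethylation followed by saponification of the acetal ester (protection then hydrolysis) leaves the acid with its phenol masked as an acid-labile ether.

Step 20
Reactants: 23 4β,6α-dihydroxy-8α,9α-(isopropylidenedioxy)-5α-daucan-7-one; 26 4-(methoxymethoxy)benzoic acid
Product: 27 4β-hydroxy-8α,9α-(isopropylidenedioxy)-6α-[4-(methoxymethoxy)benzoyloxy]-5α-daucan-7-one
Conditions: EDC·HCl, DMAP, CH2Cl2, rt
Reagents that add atoms: 4-(methoxymethoxy)benzoic acid, COCOc1ccc(cc1)C(O)=O
Why: Steglich-type carbodiimide esterification acylates the secondary 6α-hydroxyl with retention while the tertiary 4β-hydroxyl does not react.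

Step 21
Reactants: 27 4β-hydroxy-8α,9α-(isopropylidenedioxy)-6α-[4-(methoxymethoxy)benzoyloxy]-5α-daucan-7-one
Product: 28 4β,8α,9α-trihydroxy-6α-(4-hydroxybenzoyloxy)-5α-daucan-7-one (CNP0241001.1)
Conditions: HCl (3 M aq.), THF, 40 °C
Reagents that add atoms: none
Why: Acetal hydrolysis in aqueous acid removes the acetonide and the aryl methoxymethyl ether in one operation and should leave the ester, the tertiary alcohol and the base-sensitive β-hydroxy ketone intact.

**Compound list**

1 | cycloheptane-1,3-dione | O=C1CCCCC(=O)C1 | starting material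
2 | iodomethane | CI | starting material
3 | 2-methylcycloheptane-1,3-dione | CC1C(=O)CCCCC1=O | intermediate
4 | 2-methyl-3-oxocyclohept-1-en-1-yl trifluoromethanesulfonate | CC1=C(OS(=O)(=O)C(F)(F)F)CCCCC1=O | intermediate
5 | methyl 2-methyl-3-oxocyclohept-1-ene-1-carboxylate | COC(=O)C1=C(C)C(=O)CCCC1 | intermediate
6 | methyl (3R)-3-hydroxy-2-methylcyclohept-1-ene-1-carboxylate | COC(=O)C1=C(C)[C@H](O)CCCC1 | intermediate
7 | ethylmagnesium bromide | CC[Mg]Br | starting material
8 | (1R)-3-(1-hydroxycyclopropyl)-2-methylcyclohept-2-en-1-ol | OC1(CC1)C2=C(C)[C@H](O)CCCC2 | intermediate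
9 | (1R)-3-(1-hydroxycyclopropyl)-2-methylcyclohept-2-en-1-yl methyl carbonate | OC1(CC1)C2=C(C)[C@H](OC(=O)OC)CCCC2 | intermediate
10 | (4S)-5-methylspiro[3.6]dec-5-en-1-one | O=C1CC[C@@]12C(C)=CCCCC2 | intermediate
11 | isopropylmagnesium chloride | CC(C)[Mg]Cl | starting material
12 | (1R,4S)-1-isopropyl-5-methylspiro[3.6]dec-5-en-1-ol | CC(C)[C@]1(O)CC[C@@]12C(C)=CCCCC2 | intermediate
13 | (1R,4S)-1-isopropyl-5-methylspiro[3.6]dec-5-en-1-yl acetate | CC(C)[C@]1(OC(C)=O)CC[C@@]12C(C)=CCCCC2 | intermediate
14 | 14-nordauc-5-en-4β-yl acetate | CC(C)[C@]1(OC(C)=O)CC[C@]2(C)CCCCC=C21 | intermediate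
15 | 4β-acetoxy-14-nordauc-5-en-7-one | CC(C)[C@]1(OC(C)=O)CC[C@]2(C)CCCC(=O)C=C21 | intermediate
16 | 4β-acetoxydauc-5-en-7-one (C8 epimers) | CC(C)[C@]1(OC(C)=O)CC[C@]2(C)CCC(C)C(=O)C=C21 | intermediate
17 | 4β-acetoxy-7-(trimethylsilyloxy)dauca-5,7-diene | CC(C)[C@]1(OC(C)=O)CC[C@]2(C)CCC(C)=C(O[Si](C)(C)C)C=C21 | intermediate
18 | 4β-acetoxydauca-5,8-dien-7-one | CC(C)[C@]1(OC(C)=O)CC[C@]2(C)CC=C(C)C(=O)C=C21 | intermediate
19 | 4β-acetoxy-8α,9α-dihydroxydauc-5-en-7-one | CC(C)[C@]1(OC(C)=O)CC[C@]2(C)C[C@H](O)[C@](C)(O)C(=O)C=C21 | intermediate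
20 | 4β-acetoxy-8α,9α-dihydroxy-5α-daucan-7-one | CC(C)[C@]1(OC(C)=O)CC[C@]2(C)C[C@H](O)[C@](C)(O)C(=O)C[C@H]21 | intermediate
21 | 4β-acetoxy-8α,9α-(isopropylidenedioxy)-5α-daucan-7-one | CC(C)[C@]1(OC(C)=O)CC[C@]2(C)C[C@@H]3OC(C)(C)O[C@]3(C)C(=O)C[C@H]21 | intermediate
22 | 4β-hydroxy-8α,9α-(isopropylidenedioxy)-5α-daucan-7-one | CC(C)[C@]1(O)CC[C@]2(C)C[C@@H]3OC(C)(C)O[C@]3(C)C(=O)C[C@H]21 | intermediate
23 | 4β,6α-dihydroxy-8α,9α-(isopropylidenedioxy)-5α-daucan-7-one | CC(C)[C@]1(O)CC[C@]2(C)C[C@@H]3OC(C)(C)O[C@]3(C)C(=O)[C@H](O)[C@H]21 | intermediate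
24 | 4-hydroxybenzoic acid | OC(=O)c1ccc(O)cc1 | starting material
25 | methoxymethyl 4-(methoxymethoxy)benzoate | COCOC(=O)c1ccc(OCOC)cc1 | intermediate
26 | 4-(methoxymethoxy)benzoic acid | COCOc1ccc(cc1)C(O)=O | intermediate
27 | 4β-hydroxy-8α,9α-(isopropylidenedioxy)-6α-[4-(methoxymethoxy)benzoyloxy]-5α-daucan-7-one | CC(C)[C@]1(O)CC[C@]2(C)C[C@@H]3OC(C)(C)O[C@]3(C)C(=O)[C@H](OC(=O)c4ccc(OCOC)cc4)[C@H]21 | intermediate
28 | 4β,8α,9α-trihydroxy-6α-(4-hydroxybenzoyloxy)-5α-daucan-7-one (CNP0241001.1) | CC(C)[C@]1(O)CC[C@]2(C)C[C@H](O)[C@](C)(O)C(=O)[C@H](OC(=O)c3ccc(O)cc3)[C@H]21 | target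

**Step count**

Total step count: 21. Longest linear sequence: 20 steps (steps 1 to 18, 20 and 21, from cycloheptane-1,3-dione); step 19 is a side branch.

**Steps most likely to fail**

1. Step 10 (cationic ring expansion). The cation at C1 or C5 may be intercepted by the carbonyl oxygen of the neighbouring acetate, the acid may ionise the tertiary acetate, or the oxygen-bearing carbon C4 may migrate in competition with C2. The fallback sets out from alcohol 12. Acylation with (CF3CO)2O and pyridine in CH2Cl2 at 0 °C should give (1R,4S)-1-isopropyl-5-methylspiro[3.6]dec-5-en-1-yl trifluoroacetate F1, whose acyl oxygen is a far weaker base and neighbouring group and which deactivates C4 more strongly. Treatment with Tf2NH as in step 10 should give 14-nordauc-5-en-4β-yl trifluoroacetate F2. Methanolysis with K2CO3 in MeOH at 0 °C should give 14-nordauc-5-en-4β-ol F3, and acetylation (Ac2O, Et3N, DMAP) returns to the route at 14.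

2. Step 7 (palladium-catalysed ring expansion). Ionisation of the fully substituted allylic carbonate may be slow, the π-allyl complex may lose a β-hydrogen to give a diene, or the stereochemical relay may erode through exchange of palladium between the two allyl faces. The fallback sets out from diol 8. A catalytic Brønsted acid (TsOH·H2O, CH2Cl2, 0 °C) ionises the allylic alcohol and the cyclopropanol traps the allyl cation by the same 1,2-shift (vinylogous semipinacol rearrangement). This should give 5-methylspiro[3.6]dec-5-en-1-one of low enantiomeric purity F4, and preparative chromatography on a chiral stationary phase then supplies the (S)-enantiomer, rejoining the route at 10.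

3. Step 15 (directed hydrogenation). Hydrogen may be delivered to the β face if the metal binds the C4 acetate carbonyl instead of the 8α-hydroxyl, or the alkene flanked by two quaternary carbons may not react. The fallback changes the order of events and sets out from 16. Heterogeneous hydrogenation (H2, Pd/C, EtOAc) of this less encumbered enone, anti to the C1 methyl and the C4 acetoxy group, should give 4β-acetoxy-5α-daucan-7-one (C8 epimers) F5. Thermodynamic enol silylation toward the more substituted C8 (Me3SiI, (Me3Si)2NH, CH2Cl2) should give 4β-acetoxy-7-(trimethylsilyloxy)-5α-dauc-7-ene F6, and Pd(OAc)2 in MeCN should give 4β-acetoxy-5α-dauc-8-en-7-one F7. Dihydroxylation with OsO4 and NMO from the α face rejoins the route at 20.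

**Further compounds**

F1 | step 10 | (1R,4S)-1-isopropyl-5-methylspiro[3.6]dec-5-en-1-yl trifluoroacetate | CC(C)[C@]1(OC(=O)C(F)(F)F)CC[C@@]12C(C)=CCCCC2
F2 | step 10 | 14-nordauc-5-en-4β-yl trifluoroacetate | CC(C)[C@]1(OC(=O)C(F)(F)F)CC[C@]2(C)CCCCC=C21
F3 | step 10 | 14-nordauc-5-en-4β-ol | CC(C)[C@]1(O)CC[C@]2(C)CCCCC=C21
F4 | step 7 | 5-methylspiro[3.6]dec-5-en-1-one of low enantiomeric purity | O=C1CCC12C(C)=CCCCC2
F5 | step 15 | 4β-acetoxy-5α-daucan-7-one (C8 epimers) | CC(C)[C@]1(OC(C)=O)CC[C@]2(C)CCC(C)C(=O)C[C@H]21
F6 | step 15 | 4β-acetoxy-7-(trimethylsilyloxy)-5α-dauc-7-ene | CC(C)[C@]1(OC(C)=O)CC[C@]2(C)CCC(C)=C(O[Si](C)(C)C)C[C@H]21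
F7 | step 15 | 4β-acetoxy-5α-dauc-8-en-7-one | CC(C)[C@]1(OC(C)=O)CC[C@]2(C)CC=C(C)C(=O)C[C@H]21
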